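Readings and results stem from a simulated flask with constants of no real substance.

The north-west run, with 0.19 mM of J against 0.20 mM of Q, has J as its limiting reagent, and its ledger of J shows where that charge went.

| flask | Q | J | remark | time |
|---|---|---|---|---|
| north-west | 0.20 mM | 0.19 mM | run made earlier |  |
| east | 0.10 mM | 0.19 mM | run made earlier |  |
| south-west | 0.15 mM | 0.19 mM | run made earlier |  |
| west | 0.20 mM | 0.29 mM | run made earlier |  |
| Wednesday's | 0.20 mM | 0.190 mM | everything together at the start | 3.0 min |
| Monday's | 0.20 mM (fed, over 12 s) | 0.190 mM | all else is in the flask from the start; the feed brings no volume worth counting | 3.0 min |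
| Friday's | 0.20 mM (fed, over 2.0 min) | 0.190 mM | all else is in the flask from the start; the feed brings no volume worth counting | 3.0 min |
| Tuesday's | 0.20 mM | 0.190 mM (fed, over 2.0 min) | all else is in the flask from the start; the feed brings no volume worth counting | 3.0 min |

north-west run (percent of the Q charged)

| time / min | Z / % | X / % |
|---|---|---|
| 0.200 | 12.6 | 5.7 |
| 0.667 | 14.6 | 11.8 |
| 1.00 | 15.0 | 12.8 |
| 1.50 | 14.1 | 13.8 |
| 2.50 | 14.7 | 13.7 |
| 3.00 | 14.8 | 14.5 |

east run (percent of the Q charged)

| time / s | Z / % | X / % |
|---|---|---|
| 10.0 | 12.4 | 4.9 |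
| 15.0 | 13.6 | 8.2 |
| 25.0 | 14.4 | 12.0 |
| 40.0 | 15.5 | 15.7 |
| 60.0 | 14.9 | 17.0 |
| 120 | 15.0 | 19.7 |

south-west run (percent of the Q charged)

| time / s | Z / % | X / % |
|---|---|---|
| 20.0 | 14.2 | 9.5 |
| 40.0 | 14.6 | 13.6 |
| 50.0 | 14.9 | 14.8 |
| 80.0 | 15.0 | 15.9 |
| 90.0 | 15.1 | 15.7 |
| 120 | 15.4 | 17.2 |

west run (percent of the Q charged)

| time / s | Z / % | X / % |
|---|---|---|
| 10.0 | 13.9 | 9.7 |
| 15.0 | 14.3 | 13.4 |
| 30.0 | 15.1 | 18.1 |
| 60.0 | 14.9 | 21.0 |
| 120 | 14.8 | 21.2 |

(standard deviation of a reading: 0.5 percentage points)

1. the best flask by share of Z in Z plus X; "all alike" if 1.5 percentage points covers them all (Wednesday's / Monday's / Friday's / Tuesday's / all alike)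
2. share of Z in Z plus X at the end, Wednesday's
3. share of Z in Z plus X at the end, Monday's
4. share of Z in Z plus X at the end, Friday's
5. share of Z in Z plus X at the end, Tuesday's



At 3.00 min in the north-west run, Z holds 0.0296 mM of J, one per molecule, and X holds 0.0580 mM, two per molecule. Together they hold 46.1% of the charge; this is the captured share, the J held in Z and X per J charged. The closing entry, 0.102 mM of J, stands in neither adduct, although Z and X together account for 29.3% of the Q.

At the same J charge, the last readings, taken at 120 s and so earlier than the north-west one, give 28.6% in the east run, with 0.10 mM of Q, and 39.3% in the south-west run, with 0.15 mM. The captured share therefore climbs with [Q], so the uncaptured J leaves by a route that competes with capture.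

This gives an estimate of my own for Friday's. In the north-west run, X stands at 81.4% of its last reading by 0.667 min, so that is taken as the working time of J. By then Friday's feed has delivered 0.0667 mM of Q, less than the east charge. Scaling the east share in proportion to [Q] is a rough step, since going from the east charge of Q to the north-west charge raises the share by a factor of 1.61, less than the ratio of the charges; it gives a captured share near 19.1% for Friday's. That is a share of J, not the share of Z that is asked for.

The forecast names Friday's as best, with 50.5% for Wednesday's, 58% for Monday's, 61% for Friday's and 35% for Tuesday's, where it reasons: “slow J feed gives more total exposure (less J wasted), pushing Q further along, so more X”.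

The flasks give 49.9% for Wednesday's, 53.9% for Monday's, 63.3% for Friday's and 51.4% for Tuesday's, so Friday's is best. The forecast and the flasks part on Tuesday's, which stands 16 percentage points above the forecast's figure.

    Q + J → Z (k = 140 M⁻¹ s⁻¹)
    J + Z → X (k = 600 M⁻¹ s⁻¹)
    J + X → E (k = 160 M⁻¹ s⁻¹)
    J ⇌ L (K = 3.30, k = 0.0220 s⁻¹)
    J → D (k = 0.0210 s⁻¹)

The captured share at the end is 47.1% in Wednesday's, 45.1% in Tuesday's and 20.3% in Friday's. At 0.308 min in Friday's, the half-life of J by the step from J + Z to X is 7.1 min, far longer than the 0.403 min relaxation half-life of J and L by their own step, both ways together. The neighbour of Friday's with 0.34 mM of Q captures 27.7% of its J and ends with a share of Z of 65.9%.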